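## Retrosynthetic overview

- The C10 angelate and the C6 anisoate are cut back to the two carbinols, and the C4 isopropyl carbinol to a C4 ketone (isopropyl addition anti to the C5–C6 bond).
- The C6–C7 and C1–C10 bonds of the seven-membered ring B are formed together in a silyl-cation-catalysed (4+3) cycloaddition. The partners are an O-silylated cyclopentenecarbaldehyde (C6–C5–C1 as a 1-silyloxyallyl cation) and the silyl dienol ether of 3-methylbut-2-enal (C7–C8(Me)=C9–C10); a 1,2-hydride shift from C4 to C5 ends the step.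
- Enabling feature: ring B is an isoprene unit (C7–C10) held between two oxygenated carbons (C6 and C10) that are both former aldehyde carbons. Ring A carries the C4 oxygen directly beside the ring-fusion C5–H, which is the retron of a semipinacol hydride shift that quenches the C5 cation and turns the C4 silyl ether into the ketone.
- Ring order: ring A (cyclopentene) comes from 2-bromo-3-methylcyclopent-2-en-1-one with one pre-set stereocentre (C4, CBS reduction). Ring B is closed in the key step, where that centre controls C1, C5, C6 and C10, is erased, and is later rebuilt at C4.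

Key step: step 5

Remark: bicyclic compounds carry daucane locants (ring A = C1 quaternary methyl-bearing fusion carbon, C2, C3, C4, C5 fusion CH; ring B = C1, C5, C6, C7, C8, C9, C10), also in the bicyclo[5.3.0]decane names; β is the face of the C1 methyl, α the opposite face; 2-bromo-3-methylcyclopent-2-en-1-one is taken as a commercial starting material.

## Route

Step 1
Reactants: 1 2-bromo-3-methylcyclopent-2-en-1-one
Product: 2 (S)-2-bromo-3-methylcyclopent-2-en-1-ol
Conditions: (R)-2-methyl-CBS-oxazaborolidine (C18H20BNO, 10 mol %), BH3·SMe2, THF, −20 °C; MeOH quench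
Reagents that add atoms: none
Why: Corey–Bakshi–Shibata reduction: the catalyst–borane complex binds the carbonyl oxygen anti to the bromoalkenyl (large) substituent and delivers hydride to one face, which with the (R)-oxazaborolidine should set the C4 carbinol as (S), as is usual for 2-haloenones.

Step 2
Reactants: 2 (S)-2-bromo-3-methylcyclopent-2-en-1-ol
Product: 3 (S)-[(2-bromo-3-methylcyclopent-2-en-1-yl)oxy]triethylsilane
Conditions: Et3SiCl, imidazole, CH2Cl2, 0 °C
Reagents that add atoms: chlorotriethylsilane, CC[Si](Cl)(CC)CC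
Why: Imidazole-promoted silylation of a secondary allylic alcohol leaves the stereocentre untouched, and triethylsilyl is chosen because it later acts as the silyl chain carrier of the key step and as the selectively removable group on O6.

Step 3
Reactants: 3 (S)-[(2-bromo-3-methylcyclopent-2-en-1-yl)oxy]triethylsilane
Product: 5 (S)-2-methyl-5-(triethylsilyloxy)cyclopent-1-ene-1-carbaldehyde, via vinyllithium 4 (not isolated)
Conditions: t-BuLi (2.1 equiv), THF, −78 °C; DMF, −78 → 0 °C; aq NH4Cl
Reagents that add atoms: N,N-dimethylformamide, CN(C)C=O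
Why: Bromine–lithium exchange on the vinyl bromide at −78 °C followed by formylation of the vinyllithium with DMF (Bouveault aldehyde synthesis) is standard for 2-bromocycloalkenyl silyl ethers and does not touch the C4 centre.

Step 4
Reactants: 6 3-methylbut-2-enal
Product: 7 (E)-triisopropyl[(3-methylbuta-1,3-dien-1-yl)oxy]silane
Conditions: i-Pr3SiOTf, Et3N, Et2O, 0 °C → rt
Reagents that add atoms: triisopropylsilyl trifluoromethanesulfonate, CC(C)[Si](OS(=O)(=O)C(F)(F)F)(C(C)C)C(C)C
Why: O-Silylation of the enal and γ-deprotonation by Et3N (silyl dienol ether formation by soft enolisation) give the conjugated 1-silyloxydiene, and the E enol ether is expected because the oxocarbenium ion is deprotonated in its s-trans form.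

Step 5
Reactants: 5 (S)-2-methyl-5-(triethylsilyloxy)cyclopent-1-ene-1-carbaldehyde; 7 (E)-triisopropyl[(3-methylbuta-1,3-dien-1-yl)oxy]silane (1.3 equiv)
Product: 10 (1S,5S,6S,10R)-1,8-dimethyl-6-(triethylsilyloxy)-10-(triisopropylsilyloxy)bicyclo[5.3.0]dec-8-en-4-one, via silyloxyallyl cation 8 (not isolated), via cycloheptenyl cation 9 (not isolated)
Conditions: Et3SiNTf2 (5 mol %, from Tf2NH and allyltriethylsilane), CH2Cl2, −78 → −40 °C; then Et3N, aq NaHCO3
Reagents that add atoms: none
Why: Proposed new method: Et3Si+ from Et3SiNTf2 silylates the formyl oxygen of 5 to give the s-trans 1-silyloxyallyl cation 8 (C6–C5–C1), the s-cis diene 7 adds across its termini (nucleophilic CH2 terminus C7 to the oxocarbenium carbon C6, C10 to C1) to give cycloheptenyl cation 9, and a suprafacial 1,2-hydride shift from C4 to C5 then gives the O-silylated C4 ketone, which hands Et3Si+ to the next molecule of 5, so that the silyl group formally travels from O4 to O6. The closest known reaction types are the Lewis-acid-promoted formal (4+3) annulation of α-substituted enals with dienes, in which the cycloheptenyl cation is likewise quenched by a 1,2-hydride shift, (4+3) cycloadditions of heteroatom-stabilised allyl cations that have one exocyclic terminus, γ-selective vinylogous Mukaiyama aldol additions of this type of dienol ether, and semipinacol hydride shifts next to silyl ethers; what is new is that the hydride is taken from the silyloxy carbon C4 and not from C6, so that C6 keeps both its hydrogen and its oxygen. Ring B (seven-membered) is closed by the intermolecular (4+3) cycloaddition through a compact, boat-like transition state (if the process is stepwise, the second bond is a seven-membered cation–olefin closure of the C5=C1 alkene onto the C10 silyloxocarbenium ion), while ring A is carried in from 5. The C4 silyloxy group shields the β-face of the planar cation, so the diene adds to the α-face, where C4–H also lies, which sets C1 (methyl β) and delivers the hydride to C5 on the α-face (trans ring fusion); the s-trans (W-shaped) silyloxocarbenium geometry sets C6 (oxygen α, trans to the C1 methyl), and the E enol ether in the compact arrangement sets C10 (oxygen α, cis to O6). The step needs (a) bonding of C7 to C6 and not to the hindered terminus C1, secured by the polarity of the dienol ether and the accessible oxocarbenium carbon, (b) closure of the second bond before the open-chain silyloxocarbenium ion is lost, favoured by the non-nucleophilic triflimide counter-ion and the s-cis-biased 3-methyl diene, and (c) migration of the C4 hydrogen rather than of the C6 hydrogen or of C7, favoured because C4–H is aligned with the empty orbital at C5 on the α-face whereas C6–H lies near its nodal plane in the first-formed conformer.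

Step 6
Reactants: 10 (1S,5S,6S,10R)-1,8-dimethyl-6-(triethylsilyloxy)-10-(triisopropylsilyloxy)bicyclo[5.3.0]dec-8-en-4-one
Product: 11 (1S,4R,5S,6S,10R)-4-isopropyl-1,8-dimethyl-6-(triethylsilyloxy)-10-(triisopropylsilyloxy)bicyclo[5.3.0]dec-8-en-4-ol
Conditions: i-PrMgCl, CeCl3, THF, −78 → −20 °C; aq NH4Cl
Reagents that add atoms: isopropylmagnesium chloride, CC(C)[Mg]Cl
Why: Organocerium 1,2-addition (Grignard reagent transmetallated to CeCl3) suppresses enolisation and β-elimination of the β-silyloxy ketone, and the reagent should attack the cyclopentanone on the α-face, anti to the C5–C6 bond and to the β-methyl on C1, so that the new C4 hydroxyl is β (4R) as in the target.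

Step 7
Reactants: 11 (1S,4R,5S,6S,10R)-4-isopropyl-1,8-dimethyl-6-(triethylsilyloxy)-10-(triisopropylsilyloxy)bicyclo[5.3.0]dec-8-en-4-ol
Product: 12 (1S,4R,5S,6S,10R)-4-isopropyl-1,8-dimethyl-10-(triisopropylsilyloxy)bicyclo[5.3.0]dec-8-ene-4,6-diol
Conditions: pyridinium p-toluenesulfonate (cat), MeOH/CH2Cl2, 0 °C
Reagents that add atoms: none
Why: Acid-catalysed methanolysis (selective desilylation) removes the triethylsilyl ether much faster than the bulkier triisopropylsilyl ether and does not affect the tertiary alcohol or the alkene.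

Step 8
Reactants: 12 (1S,4R,5S,6S,10R)-4-isopropyl-1,8-dimethyl-10-(triisopropylsilyloxy)bicyclo[5.3.0]dec-8-ene-4,6-diol; 13 4-methoxybenzoyl chloride
Product: 14 (1S,4R,5S,6S,10R)-4-hydroxy-4-isopropyl-1,8-dimethyl-10-(triisopropylsilyloxy)bicyclo[5.3.0]dec-8-en-6-yl 4-methoxybenzoate
Conditions: 4-(dimethylamino)pyridine (cat), pyridine, CH2Cl2, 0 °C → rt
Reagents that add atoms: none
Why: Nucleophilic-catalysis acylation (acid chloride with 4-(dimethylamino)pyridine) esterifies the secondary C6 hydroxyl only, since the tertiary C4 hydroxyl is too hindered to be acylated under these conditions.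

Step 9
Reactants: 14 (1S,4R,5S,6S,10R)-4-hydroxy-4-isopropyl-1,8-dimethyl-10-(triisopropylsilyloxy)bicyclo[5.3.0]dec-8-en-6-yl 4-methoxybenzoate
Product: 15 (1S,4R,5S,6S,10R)-4,10-dihydroxy-4-isopropyl-1,8-dimethylbicyclo[5.3.0]dec-8-en-6-yl 4-methoxybenzoate
Conditions: Bu4NF, AcOH, THF, 0 °C → rt
Reagents that add atoms: none
Why: Fluoride-induced desilylation cleaves the Si–O bond of the triisopropylsilyl ether, and buffering with acetic acid keeps the medium non-basic so that the anisoate should neither migrate nor be hydrolysed.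

Step 10
Reactants: 15 (1S,4R,5S,6S,10R)-4,10-dihydroxy-4-isopropyl-1,8-dimethylbicyclo[5.3.0]dec-8-en-6-yl 4-methoxybenzoate; 16 angelic acid [(Z)-2-methylbut-2-enoic acid]
Product: 18 (1S,4R,5S,6S,10R)-4-hydroxy-4-isopropyl-1,8-dimethyl-6-(4-methoxybenzoyloxy)bicyclo[5.3.0]dec-8-en-10-yl (Z)-2-methylbut-2-enoate (the target CNP0168729.1), via mixed anhydride 17 (not isolated)
Conditions: 16, 2,4,6-Cl3C6H2COCl, Et3N, toluene, rt; then 15, toluene, 80 °C
Reagents that add atoms: none
Why: Yamaguchi esterification through the mixed anhydride 17, run without a nucleophilic catalyst, is the usual way to transfer an angeloyl group without Z to E isomerisation, the alcohol attacking the less hindered angeloyl carbonyl and the tertiary C4 hydroxyl staying free.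

## Compound list

1 | 2-bromo-3-methylcyclopent-2-en-1-one | CC1=C(Br)C(=O)CC1 | starting material
2 | (S)-2-bromo-3-methylcyclopent-2-en-1-ol | O[C@H]1CCC(C)=C1Br | intermediate
3 | (S)-[(2-bromo-3-methylcyclopent-2-en-1-yl)oxy]triethylsilane | CC[Si](CC)(CC)O[C@H]1CCC(C)=C1Br | intermediate
4 | (S)-[2-methyl-5-(triethylsilyloxy)cyclopent-1-en-1-yl]lithium (not isolated) | CC[Si](CC)(CC)O[C@H]1CCC(C)=C1[Li] | intermediate
5 | (S)-2-methyl-5-(triethylsilyloxy)cyclopent-1-ene-1-carbaldehyde | CC[Si](CC)(CC)O[C@H]1CCC(C)=C1C=O | intermediate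
6 | 3-methylbut-2-enal | CC(C)=CC=O | starting material
7 | (E)-triisopropyl[(3-methylbuta-1,3-dien-1-yl)oxy]silane | C=C(C)/C=C/O[Si](C(C)C)(C(C)C)C(C)C | intermediate
8 | O-triethylsilyl oxocarbenium ion of 5 (1-silyloxyallyl cation C6–C5–C1), triflimide salt (not isolated) | CC[Si](CC)(CC)O[C@H]1CCC(C)=C1C=[O+][Si](CC)(CC)CC.O=S(=O)([N-]S(=O)(=O)C(F)(F)F)C(F)(F)F | intermediate
9 | (1S,4S,6S,10R)-1,8-dimethyl-4,6-bis(triethylsilyloxy)-10-(triisopropylsilyloxy)bicyclo[5.3.0]dec-8-en-5-ylium (C5 cation), triflimide salt (not isolated) | CC(C)[Si](C(C)C)(C(C)C)O[C@@H]1C=C(C)C[C@H](O[Si](CC)(CC)CC)[C+]2[C@]1(C)CC[C@@H]2O[Si](CC)(CC)CC.O=S(=O)([N-]S(=O)(=O)C(F)(F)F)C(F)(F)F | intermediate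
10 | (1S,5S,6S,10R)-1,8-dimethyl-6-(triethylsilyloxy)-10-(triisopropylsilyloxy)bicyclo[5.3.0]dec-8-en-4-one (trans-fused; 5α-H, 6α-O, 10α-O, 1β-Me) | CC(C)[Si](C(C)C)(C(C)C)O[C@@H]1C=C(C)C[C@H](O[Si](CC)(CC)CC)[C@@H]2[C@]1(C)CCC2=O | intermediate
11 | (1S,4R,5S,6S,10R)-4-isopropyl-1,8-dimethyl-6-(triethylsilyloxy)-10-(triisopropylsilyloxy)bicyclo[5.3.0]dec-8-en-4-ol (4β-OH) | CC(C)[Si](C(C)C)(C(C)C)O[C@@H]1C=C(C)C[C@H](O[Si](CC)(CC)CC)[C@@H]2[C@]1(C)CC[C@@]2(O)C(C)C | intermediate
12 | (1S,4R,5S,6S,10R)-4-isopropyl-1,8-dimethyl-10-(triisopropylsilyloxy)bicyclo[5.3.0]dec-8-ene-4,6-diol | CC(C)[Si](C(C)C)(C(C)C)O[C@@H]1C=C(C)C[C@H](O)[C@@H]2[C@]1(C)CC[C@@]2(O)C(C)C | intermediate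
13 | 4-methoxybenzoyl chloride | COc1ccc(cc1)C(Cl)=O | starting material
14 | (1S,4R,5S,6S,10R)-4-hydroxy-4-isopropyl-1,8-dimethyl-10-(triisopropylsilyloxy)bicyclo[5.3.0]dec-8-en-6-yl 4-methoxybenzoate | CC(C)[Si](C(C)C)(C(C)C)O[C@@H]1C=C(C)C[C@H](OC(=O)c2ccc(OC)cc2)[C@@H]2[C@]1(C)CC[C@@]2(O)C(C)C | intermediate
15 | (1S,4R,5S,6S,10R)-4,10-dihydroxy-4-isopropyl-1,8-dimethylbicyclo[5.3.0]dec-8-en-6-yl 4-methoxybenzoate | O[C@@H]1C=C(C)C[C@H](OC(=O)c2ccc(OC)cc2)[C@@H]2[C@]1(C)CC[C@@]2(O)C(C)C | intermediate
16 | angelic acid [(Z)-2-methylbut-2-enoic acid] | C/C=C(/C)C(=O)O | starting material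
17 | (Z)-2-methylbut-2-enoic 2,4,6-trichlorobenzoic anhydride (not isolated) | C/C=C(/C)C(=O)OC(=O)c1c(Cl)cc(Cl)cc1Cl | intermediate
18 | CNP0168729.1: (1S,4R,5S,6S,10R)-4-hydroxy-4-isopropyl-1,8-dimethyl-6-(4-methoxybenzoyloxy)bicyclo[5.3.0]dec-8-en-10-yl (Z)-2-methylbut-2-enoate | C/C=C(/C)C(=O)O[C@@H]1C=C(C)C[C@H](OC(=O)c2ccc(OC)cc2)[C@@H]2[C@]1(C)CC[C@@]2(O)C(C)C | target

## Step count and risks

Total step count: 10. Longest linear sequence: 9 steps (steps 1, 2, 3, 5, 6, 7, 8, 9, 10); step 4 is a one-step branch.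

**Step 5.** The cationic cascade may stop after the first C–C bond and release the open-chain vinylogous aldol product. The diene may instead attack the hindered terminus C1 and close a six-membered ring. The cation may also end by migration of the C6 hydrogen or of C7 instead of the C4 hydrogen, and a loose transition state would erode the configuration at C10.

Fallback with known chemistry, from enal 5 back to ketone 10. The aldehyde is condensed with 2-(trifluoromethyl)benzenesulfonohydrazide to the N-sulfonylhydrazone F1. NaH and Rh2(OAc)4 in CH2Cl2 in the presence of diene 7 release the donor vinylcarbene, which cyclopropanates the 1,1-disubstituted C7=C8 bond on the face away from the C4 silyloxy group to give the cis-divinylcyclopropane F2. This should undergo Cope rearrangement through the obligatory boat transition state to the cycloheptadiene F3 (C5=C6 and C8=C9, with C1 and C10 as in the main route). Pyridinium p-toluenesulfonate in MeOH gives the allylic alcohol F4, and MnO2 the enone F5. Conjugate borylation (B2pin2, CuCl, NaOt-Bu, the enantiomer of 1-[2-(diphenylphosphino)ferrocenyl]ethyldicyclohexylphosphine (Josiphos) that gives the drawn C6 configuration, MeOH) places boron on C6 under ligand control and protonates C5 anti to the angular methyl to give the β-boryl ketone F6. NaBO3 oxidises the C–B bond with retention to the β-hydroxy ketone F7, and Et3SiCl/imidazole returns to 10.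

**Step 6.** Enolisation of the hindered ketone with β-elimination of the C6 silyloxy group, or reduction by β-hydride transfer from the isopropyl reagent, may outrun addition.

Fallback from ketone 10 back to alcohol 11. Isopropenylmagnesium bromide with CeCl3 (THF, −78 °C), a smaller sp2 nucleophile without a β-hydrogen, should give the isopropenyl carbinol F8 with the same facial sense. Hydrogenation with RhCl(PPh3)3 under H2 (benzene, rt) should saturate only the 1,1-disubstituted alkene, leaving the trisubstituted C8=C9 bond, to give 11.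

**Step 10.** Acylation of the hindered allylic C10 hydroxyl next to the quaternary carbon may be slow, and the (Z)-acyl unit may isomerise to the (E)-isomer when the reaction is forced.

Fallback from alcohol 15 to target 18. The alcohol is esterified (dicyclohexylcarbodiimide, 4-(dimethylamino)pyridine, CH2Cl2) with 2-[bis(2,2,2-trifluoroethoxy)phosphoryl]propanoic acid to give the phosphonate ester F9. A Still–Gennari olefination (KN(SiMe3)2, 2 equiv, 18-crown-6, THF, −78 °C; then acetaldehyde) then builds the (Z)-2-methylbut-2-enoate on the molecule and arrives at 18.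

Further compounds
F1 | step 5 | N'-{(E)-[(S)-2-methyl-5-(triethylsilyloxy)cyclopent-1-en-1-yl]methylidene}-2-(trifluoromethyl)benzenesulfonohydrazide | CC[Si](CC)(CC)O[C@H]1CCC(C)=C1/C=N/NS(=O)(=O)c1ccccc1C(F)(F)F
F2 | step 5 | cis-divinylcyclopropane: triethyl{[(S)-3-methyl-2-{2-methyl-2-[(E)-2-(triisopropylsilyloxy)ethenyl]cyclopropyl}cyclopent-2-en-1-yl]oxy}silane, cyclopentenyl and silyloxyvinyl groups cis | CC[Si](CC)(CC)O[C@H]1CCC(C)=C1[C@@H]1C[C@]1(C)/C=C/O[Si](C(C)C)(C(C)C)C(C)C
F3 | step 5 | (1S,4S,10R)-1,8-dimethyl-4-(triethylsilyloxy)-10-(triisopropylsilyloxy)bicyclo[5.3.0]deca-5,8-diene | CC(C)[Si](C(C)C)(C(C)C)O[C@@H]1C=C(C)CC=C2[C@]1(C)CC[C@@H]2O[Si](CC)(CC)CC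
F4 | step 5 | (1S,4S,10R)-1,8-dimethyl-10-(triisopropylsilyloxy)bicyclo[5.3.0]deca-5,8-dien-4-ol | CC(C)[Si](C(C)C)(C(C)C)O[C@@H]1C=C(C)CC=C2[C@]1(C)CC[C@@H]2O
F5 | step 5 | (1S,10R)-1,8-dimethyl-10-(triisopropylsilyloxy)bicyclo[5.3.0]deca-5,8-dien-4-one | CC(C)[Si](C(C)C)(C(C)C)O[C@@H]1C=C(C)CC=C2[C@]1(C)CCC2=O
F6 | step 5 | (1S,5R,6S,10R)-1,8-dimethyl-6-(4,4,5,5-tetramethyl-1,3,2-dioxaborolan-2-yl)-10-(triisopropylsilyloxy)bicyclo[5.3.0]dec-8-en-4-one | CC(C)[Si](C(C)C)(C(C)C)O[C@@H]1C=C(C)C[C@H](B3OC(C)(C)C(C)(C)O3)[C@@H]2[C@]1(C)CCC2=O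
F7 | step 5 | (1S,5S,6S,10R)-6-hydroxy-1,8-dimethyl-10-(triisopropylsilyloxy)bicyclo[5.3.0]dec-8-en-4-one | CC(C)[Si](C(C)C)(C(C)C)O[C@@H]1C=C(C)C[C@H](O)[C@@H]2[C@]1(C)CCC2=O
F8 | step 6 | 4-isopropenyl analogue of 11: 1,8-dimethyl-4-(prop-1-en-2-yl)-6-(triethylsilyloxy)-10-(triisopropylsilyloxy)bicyclo[5.3.0]dec-8-en-4-ol, same configuration as 11 | CC(C)[Si](C(C)C)(C(C)C)O[C@@H]1C=C(C)C[C@H](O[Si](CC)(CC)CC)[C@@H]2[C@]1(C)CC[C@@]2(O)C(C)=C
F9 | step 10 | 10-O-{2-[bis(2,2,2-trifluoroethoxy)phosphoryl]propanoyl} derivative of 15 | CC(C(=O)O[C@@H]1C=C(C)C[C@H](OC(=O)c2ccc(OC)cc2)[C@@H]2[C@]1(C)CC[C@@]2(O)C(C)C)P(=O)(OCC(F)(F)F)OCC(F)(F)F
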